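## Structural features

The target is a linear trimer of three 2-(4-hydroxyphenyl)chromane-3,5,7-triol (flavan-3-ol) units. C4 of the top unit is bonded to C8 of the middle unit, and C4 of the middle unit to C8 of the bottom unit, so two diaryl-substituted methine carbons hold three phloroglucinol-type rings A together. Top and bottom units are 2,3-cis and (2R,3R), as in (−)-epiafzelechin, and the top unit is 3,4-trans (4R). Reading the stereodescriptors of the middle unit shows that it is (2S,3S,4R): the mirror-image 2,3-cis series with a 3,4-trans bond to the bottom unit, so it cannot be taken from the natural monomer. Top and middle units each carry three contiguous stereocenters C2–C3–C4 on ring C and the bottom unit two, eight in all. The fragile points are the nine free phenols (air oxidation), the two C4–C8 bonds (ionisation at C4 under acid) and C2 (epimerisation under base through opening of ring C when the 4′-phenol is free), so the end game must be neutral. The real difficulty is the middle unit: a ring C of the unnatural enantiomeric series must be created with three defined stereocenters between two bulky chiral flavan units, on a ring A that is substituted at C8 and fused at C4a/C8a. The key step uses the fact that O1–C8a–C4a–C4 of the middle unit is the skeleton of an o-quinone methide whose methide carbon (C4) can already carry C8 of the bottom unit. C2–C3 is a cis-disubstituted two-carbon piece that can be delivered as a Z-alkene with boron standing in for the 3-hydroxyl, so that a hetero-Diels–Alder reaction forms C3–C4 and O1–C2 and closes ring C.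

## Logic of the disconnections

19 to 18. Eleven O–H bonds of 19 (nine phenols and the 3-hydroxyls of the top and bottom units) are traced back to O–CH2Ph bonds. Free phenols and acid-labile interflavan bonds cannot be carried through cation, organolithium and boron chemistry. The gain is an oxidation-stable carrier with a single free hydroxyl. The forward step must be a neutral hydrogenolysis that spares both C4–C8 bonds and the three benzylic C2–O1 bonds.

18 to 17. The C3–O bond of the middle unit is exchanged for a C3–B bond. Boron can ride on an alkene carbon into a cycloaddition without reversing the polarity of the alkene, which an oxygen substituent would do. The gain is that the 3-hydroxyl becomes part of the two-carbon partner. The forward step must oxidise a hindered secondary C–B bond with retention and without elimination towards O1.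

17 to 12 and 15 (through 16). C3–C4 and O1–C2 of the middle ring C are cut together in a retro-[4+2] sense, giving 16 and 15; 16 is 12 minus the elements of water. This is the one place where the mirror-image middle unit can be made de novo with all three stereocenters in one event, at a stage where both interflavan carbons are already attached. The gain is the removal of a ring and three stereocenters. The forward step needs control of the methide face by a chiral acid, an endo topology on a Z-configured methide, and retention of the alkene geometry.

15 to 13 and 14. The C–B and C–H bonds across the alkene are cut. Both fragments are commercial. The forward step must be a formal trans-addition of H–B, because ordinary syn-hydroboration would give the E isomer and hence the wrong 2,3-relationship.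

12 to 8 and 9 (through 10 and 11). The bond between the carbinol carbon (future C4 of the middle unit) and C8 of the bottom unit is cut. A carbonyl addition is the most dependable way to join two hindered, electron-rich arenes at one carbon, and the configuration formed is irrelevant. The gain is a split into a top-plus-ring-A half and the bottom unit. The forward step needs a C8-specific metalation and a free phenol that is kept as its salt.

9 to 3. The C8–Br bond is cut. It is the handle that makes C8 and not C6 of the bottom unit the nucleophilic carbon, and it demands a regioselective bromination.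

8 to 6 (through 7). The C4a–CHO bond is cut. The free phenol of 6 can direct a one-carbon electrophile to its only free ortho carbon, so no protecting-group step is needed. The forward step must be strictly ortho-selective, leaving the CH between the two benzyloxy groups alone.

6 to 4 and 5. The bond from C4 of the top unit to C8 of the middle ring A is cut. Attack on a flavan-4-yl cation occurs trans to the 3-substituent and so gives the required top C4 configuration. Partner 5 already carries two benzyl ethers and the single free phenol in the pattern needed in 12, which avoids selective protection of a triol. The forward step must alkylate ortho to the hydroxyl of 5 and not between its two ether groups.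

4 to 3. The C4–O bond is cut. Oxidation of the doubly activated C4–H bond is the standard way to reach the C4 cation, and it must not touch C2–H or the benzyl ethers.

3 to 2 to 1. The benzyl ether bonds are cut, phenolic ones first and then the 3-O ether. One stock of 3 serves as the source of both the top unit (through 4) and the bottom unit (through 9).

## Other disconnections considered

Alternative 1: The cut is O1–C2 and C4–C8(bottom) of the middle unit. It leads back to the cyclopropyl pivalate A1, whose three ring carbons are the future C2, C3 and C4 and whose ring-A phenol is free, with 3 as the nucleophile. In the forward key step anodic one-electron oxidation of the arylcyclopropane gives a radical cation, the phenol opens the C2–C4 bond by attack at C2 with inversion, a second electron is removed, and C8 of 3 captures the C4 cation trans to the 3-pivaloyloxy group to give A2. In its favour, two bonds and ring C form in one operation, and the bottom unit enters as the plain arene 3 without bromination or lithiation, which is better than the chosen plan. The C4 configuration would rest on the well-founded trans attack on a 3-oxygenated flavan-4-yl cation, possibly reinforced by the neighbouring pivaloate, which is also on firmer ground than the endo/exo question of the chosen plan. Against it, A1 needs three defined stereocenters on the cyclopropane (aryl trans to pivaloyloxy, since opening at C2 inverts), which only moves the asymmetric problem into a multistep precursor synthesis. The anode has no evident reason to prefer the arylcyclopropane over the many benzyloxyarene rings of A1 and 3, and an oxidisable nucleophile under a two-electron oxidation would call for a cation-pool protocol at the least. After the key step, pivaloate removal and hydrogenolysis are needed, which equals the two closing steps of the chosen plan. Overall the step count is probably higher because of A1, and the closed-shell acid catalysis of the chosen plan tolerates electron-rich arenes far better.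

Alternative 2: The cut is C4–C4a and O1–C2 of the middle unit. It leads to the enal A3 (a propenal on C8 of the bottom unit, its β-carbon being the future C4) and the locally symmetric dihydroxyarene A4 (top unit on a 4-benzyloxy-2,6-dihydroxyphenyl ring). In the forward key step a diarylprolinol silyl ether forms the iminium ion of A3, A4 adds through either of its two equivalent ring CH positions, and the neighbouring phenol closes the lactol to give A5. In its favour, amine-catalysed Friedel–Crafts addition of electron-rich phenols to enals with hemiacetal closure is an established reaction type, so on precedent this alternative is better than the chosen plan. The symmetric ring also removes any regiochemical question on ring A and needs no lithium or boron chemistry, which is at least equal. Against it, A5 holds only C4 of the three stereocenters and lacks both the C2 aryl group and the C3 oxygen. These would have to be introduced afterwards by oxidation of the lactol carbon, hydroxylation next to it, aryl addition and reductive closure, each with its own stereochemical question, and the free 7-hydroxyl would also need benzylation. The iminium ion of A3 is hindered by two ortho oxygen substituents and deactivated by its electron-rich aryl group. In convergence the two plans are equal, but after the key step this alternative needs at least four or five further steps against two.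

Alternative 3: The cut is C4–C4a and C4–C8(bottom). It leads to the open-chain aldehyde A6, in which O1 of ring A is already bonded to C2, C2 and C3 are preformed stereocenters and C4 is the formyl carbon, with 3 again as the nucleophile. In the forward key step BF3·OEt2 activates the aldehyde, C4a attacks it to close ring C, the resulting 4-hydroxyl ionises and C8 of 3 adds trans to the 3-benzyloxy group to give A7. In its favour, A7 needs only hydrogenolysis, one step fewer after the key step than the chosen plan, which is better. The bottom unit again enters as 3 without bromination or lithiation, which is better, and the second half of the step is the established trans-selective arylation of a flavan-4-yl cation with no catalyst-controlled face selection, which is better founded. Against it, the burden moves to A6. Its O1–C2 ether has to be formed with defined configuration between a hindered phenol and a 4-alkoxybenzylic carbon that ionises easily. Its α-benzyloxy aldehyde can epimerise at C3 and can lose the aryloxy group by β-elimination. Under BF3·OEt2 the benzylic C2–O1 bond may ionise before or after cyclisation. The (2S,3S) configuration would still have to come from a separate asymmetric step, so the step count to A6 is comparable to that to 12. Overall the length is similar, with the risk placed in the precursor where the chosen plan places it in the key step.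

Key step: step 9

Assumption: (R)-TRIP is written as the enantiomer of the acid that leaves open the methide face leading to 17; should this pairing with the two (2R,3R) units prove mismatched, the (S)-acid takes its place.
Remark: 12 is used as the mixture of carbinol epimers, because that carbon becomes trigonal in 16.

## Route

Step 1
Reactants: 1 (−)-epiafzelechin
Product: 2 5,7,4′-tri-O-benzyl-(−)-epiafzelechin
Conditions: BnBr (3.3 equiv), K2CO3, DMF, 0 °C → rt, Ar
Reagents that add atoms: benzyl bromide, BrCc1ccccc1
Why: Williamson ether synthesis; carbonate deprotonates only the three phenols, so the 3-hydroxyl stays free, and the mild base at low temperature avoids C2 epimerisation and C-benzylation of ring A.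

Step 2
Reactants: 2 5,7,4′-tri-O-benzyl-(−)-epiafzelechin
Product: 3 3,5,7,4′-tetra-O-benzyl-(−)-epiafzelechin
Conditions: NaH, BnBr, DMF, 0 °C → rt
Reagents that add atoms: benzyl bromide, BrCc1ccccc1
Why: Williamson etherification of the secondary alkoxide; with every phenol capped, C2 can no longer epimerise by ring opening, and no stereocenter is touched.

Step 3
Reactants: 3 3,5,7,4′-tetra-O-benzyl-(−)-epiafzelechin
Product: 4 3,5,7,4′-tetra-O-benzyl-4β-(2-ethoxyethoxy)-epiafzelechin (2,3-cis-3,4-trans)
Conditions: DDQ (2 equiv), HOCH2CH2OEt, CH2Cl2, rt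
Reagents that add atoms: 2-ethoxyethanol, CCOCCO
Why: Benzylic C–H oxidation by hydride abstraction: DDQ removes hydride from C4, whose cation is stabilised by O1 and the 5,7-dioxygenated ring A, and the alcohol adds trans to the 3-benzyloxy group. The C4 configuration is of no consequence because this ether is ionised again in step 4.

Step 4
Reactants: 4 3,5,7,4′-tetra-O-benzyl-4β-(2-ethoxyethoxy)-epiafzelechin; 5 3,5-bis(benzyloxy)phenol
Product: 6 3,5-bis(benzyloxy)-2-(3,5,7,4′-tetra-O-benzyl-epiafzelechin-4β-yl)phenol
Conditions: 5 (4 equiv), TMSOTf (0.3 equiv), CH2Cl2, −78 → −30 °C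
Reagents that add atoms: none
Why: Friedel–Crafts alkylation by the flavan-4-yl cation; the arene adds anti to the 3-benzyloxy group, which sets the 3,4-trans configuration of the top C4. Attack ortho to the hydroxyl of 5 is favoured by statistics, by the smaller flanking group, and by O-to-C migration of any aryl ether formed first (the same preference that makes C8 more reactive than C6 in benzylated flavans); the excess of 5 suppresses double alkylation.

Step 5
Reactants: 6 3,5-bis(benzyloxy)-2-(3,5,7,4′-tetra-O-benzyl-epiafzelechin-4β-yl)phenol
Product: 8 4,6-bis(benzyloxy)-2-hydroxy-3-(3,5,7,4′-tetra-O-benzyl-epiafzelechin-4β-yl)benzaldehyde, via salicyl alcohol 7 (not isolated)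
Conditions: MgCl2, Et3N, (CH2O)n, THF, reflux
Reagents that add atoms: formaldehyde (as paraformaldehyde), C=O
Why: Magnesium-mediated ortho-formylation of a phenol: the magnesium aryloxide delivers formaldehyde to the only free ortho carbon, and the salicyl alcohol 7 is oxidised in the flask by hydride transfer to a second formaldehyde. The CH between the two benzyloxy groups is not reached because the electrophile is delivered through the metal-bound oxygen.

Step 6
Reactants: 3 3,5,7,4′-tetra-O-benzyl-(−)-epiafzelechin
Product: 9 8-bromo-3,5,7,4′-tetra-O-benzyl-epiafzelechin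
Conditions: NBS, CH2Cl2, −40 °C → rt
Reagents that add atoms: N-bromosuccinimide, O=C1CCC(=O)N1Br
Why: Electrophilic aromatic bromination; in 5,7-di-O-benzyl flavans C8, flanked by the ring oxygen, is more reactive than C6 between the two benzyloxy groups, and one equivalent at low temperature stops at the monobromide.

Step 7
Reactants: 9 8-bromo-3,5,7,4′-tetra-O-benzyl-epiafzelechin; 8 4,6-bis(benzyloxy)-2-hydroxy-3-(3,5,7,4′-tetra-O-benzyl-epiafzelechin-4β-yl)benzaldehyde
Product: 12 o-hydroxybenzhydrol [4,6-bis(benzyloxy)-2-hydroxy-3-(top unit-4β-yl)phenyl](3,5,7,4′-tetra-O-benzyl-epiafzelechin-8-yl)methanol (both carbinol epimers), via aryllithium 10 (not isolated), via sodium aryloxide 11 (not isolated)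
Conditions: 9, t-BuLi (2.0 equiv), THF, −78 °C; 8, NaH (1.0 equiv), THF, 0 °C; combine, −78 → −20 °C; H2O; Et3N-deactivated SiO2
Reagents that add atoms: none
Why: Bromine–lithium exchange followed by 1,2-addition of the aryllithium to the aldehyde. The phenol is kept as its sodium salt so that it neither quenches 10 nor lets the adduct expel oxide towards a quinone methide in the basic medium. The carbinol configuration is not controlled and need not be.

Step 8
Reactants: 13 1-(benzyloxy)-4-ethynylbenzene; 14 pinacolborane
Product: 15 (Z)-2-[2-(4-benzyloxyphenyl)ethenyl]-4,4,5,5-tetramethyl-1,3,2-dioxaborolane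
Conditions: 13 (1.5 equiv), [RhCl(cod)]2 (cat.), P(i-Pr)3, Et3N, cyclohexane, rt
Reagents that add atoms: none
Why: Rhodium-catalysed formal trans-hydroboration of a terminal alkyne: a 1,2-hydrogen shift gives a rhodium vinylidene, boron is delivered to the terminal carbon, and the Z-alkenylboronate results. Uncatalysed syn-hydroboration would give the E isomer.

Step 9
Reactants: 12 o-hydroxybenzhydrol (both carbinol epimers); 15 (Z)-2-[2-(4-benzyloxyphenyl)ethenyl]-4,4,5,5-tetramethyl-1,3,2-dioxaborolane
Product: 17 perbenzylated trimer carrying the pinacol boronate at C3 of the middle unit (middle ring C 2,3-cis-3,4-trans as drawn in the list), via o-quinone methide 16 (not isolated)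
Conditions: (R)-TRIP (10 mol%), 15 (3 equiv), 5 Å MS, toluene, 0 °C → rt
Reagents that add atoms: none
Why: Proposed new method: TRIP protonates the benzylic hydroxyl of 12, water leaves, and the o-quinone methide 16 stays hydrogen-bonded to the phosphate through O1; the boron-bearing alkene carbon of 15 then bonds to C4 while positive charge builds on the carbon carrying the 4-benzyloxyphenyl group, and O1 closes on that carbon before the C2–C3 bond can rotate, so ring C arises in one asynchronous inverse-demand [4+2] event, the closest known reaction type being the phosphoric-acid-catalysed [4+2] cycloaddition of o-quinone methides, generated from o-hydroxybenzhydrols, with styrenes. Ring C (O1, C2, C3, C4, C4a, C8a) closes in the cycloaddition mode, four atoms from the heterodiene and two from the alkene; in the stepwise limit the last bond is the six-membered collapse of an aryloxide/benzylic cation ion pair. C4 is set by the methide face that the chiral phosphate leaves open, which is catalyst control that has to override any bias from the two resident flavan units. C3 is set relative to C4 by the topology: A(1,3) strain with the 5-benzyloxy group turns the bottom-unit aryl to the inside (Z) position of 16, and endo placement of the cis boryl/aryl pair then puts boron trans to that aryl. C2 is set relative to C3 by suprafacial addition to the Z-alkene, which keeps aryl and boron cis. The step needs regioselectivity, secured by the cation-stabilising 4-benzyloxyphenyl group that makes the boron-bearing carbon the nucleophilic one, and chemoselectivity, secured because 12 has a single free phenol and because the pinacol ester is too weakly Lewis acidic to bind O1 and divert the reaction into 1,4-alkenyl transfer with loss of boron. The sieves take up the water so that 16 is not returned to 12.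

Step 10
Reactants: 17 perbenzylated trimer carrying the pinacol boronate at C3 of the middle unit
Product: 18 perbenzylated trimer with free 3-hydroxyl on the middle unit
Conditions: NaBO3·4H2O, THF/H2O, rt
Reagents that add atoms: sodium perborate, [Na+].[Na+].O[B-]1(O)OO[B-](O)(O)OO1
Why: Oxidation of the C–B bond by 1,2-migration of carbon from boron to peroxide oxygen, which proceeds with retention and so turns the 2,3-cis-3,4-trans boronate into the 2,3-cis-3,4-trans alcohol. The mild, weakly basic perborate spares the benzyl ethers, and the axial C3–B bond is not aligned for elimination towards O1.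

Step 11
Reactants: 18 perbenzylated trimer with free 3-hydroxyl on the middle unit
Product: 19 CNP0191553.2, epiafzelechin-(4β→8)-ent-epiafzelechin-(4α→8)-epiafzelechin
Conditions: H2 (1 atm), Pd(OH)2/C, THF/MeOH/H2O, rt
Reagents that add atoms: none
Why: Hydrogenolysis of the eleven benzyl ethers under neutral conditions, which is expected to leave the two C4–C8 bonds, the benzylic C2–O1 bonds and all eight stereocenters untouched.

## Compound list

1 | (−)-epiafzelechin, (2R,3R) | Oc1cc(O)c2c(c1)O[C@H](c1ccc(O)cc1)[C@H](O)C2 | starting material
2 | 5,7,4′-tri-O-benzyl-(−)-epiafzelechin | C(c5ccccc5)Oc1ccc([C@H]2Oc3cc(OCc5ccccc5)cc(OCc5ccccc5)c3C[C@H]2O)cc1 | intermediate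
3 | 3,5,7,4′-tetra-O-benzyl-(−)-epiafzelechin | C(c5ccccc5)Oc1ccc([C@H]2Oc3cc(OCc5ccccc5)cc(OCc5ccccc5)c3C[C@H]2OCc5ccccc5)cc1 | intermediate
4 | 3,5,7,4′-tetra-O-benzyl-4β-(2-ethoxyethoxy)-epiafzelechin (3,4-trans) | C(c5ccccc5)Oc1ccc([C@H]2Oc3cc(OCc5ccccc5)cc(OCc5ccccc5)c3[C@H](OCCOCC)[C@H]2OCc5ccccc5)cc1 | intermediate
5 | 3,5-bis(benzyloxy)phenol | Oc1cc(OCc2ccccc2)cc(OCc2ccccc2)c1 | starting material
6 | 3,5-bis(benzyloxy)-2-(3,5,7,4′-tetra-O-benzyl-epiafzelechin-4β-yl)phenol | C(c5ccccc5)Oc1ccc([C@H]2Oc3cc(OCc5ccccc5)cc(OCc5ccccc5)c3[C@H](c3c(OCc5ccccc5)cc(OCc5ccccc5)cc3O)[C@H]2OCc5ccccc5)cc1 | intermediate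
7 | salicyl alcohol: 3,5-bis(benzyloxy)-2-(hydroxymethyl)-6-(3,5,7,4′-tetra-O-benzyl-epiafzelechin-4β-yl)phenol | C(c5ccccc5)Oc1ccc([C@H]2Oc3cc(OCc5ccccc5)cc(OCc5ccccc5)c3[C@H](c3c(OCc5ccccc5)cc(OCc5ccccc5)c(CO)c3O)[C@H]2OCc5ccccc5)cc1 | intermediate
8 | 4,6-bis(benzyloxy)-2-hydroxy-3-(3,5,7,4′-tetra-O-benzyl-epiafzelechin-4β-yl)benzaldehyde | C(c5ccccc5)Oc1ccc([C@H]2Oc3cc(OCc5ccccc5)cc(OCc5ccccc5)c3[C@H](c3c(OCc5ccccc5)cc(OCc5ccccc5)c(C=O)c3O)[C@H]2OCc5ccccc5)cc1 | intermediate
9 | 8-bromo-3,5,7,4′-tetra-O-benzyl-epiafzelechin | Brc1c(OCc5ccccc5)cc(OCc5ccccc5)c2c1O[C@H](c3ccc(OCc5ccccc5)cc3)[C@H](OCc5ccccc5)C2 | intermediate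
10 | 8-lithio-3,5,7,4′-tetra-O-benzyl-epiafzelechin | [Li]c1c(OCc5ccccc5)cc(OCc5ccccc5)c2c1O[C@H](c3ccc(OCc5ccccc5)cc3)[C@H](OCc5ccccc5)C2 | intermediate
11 | sodium aryloxide of aldehyde 8 | C(c5ccccc5)Oc1ccc([C@H]2Oc3cc(OCc5ccccc5)cc(OCc5ccccc5)c3[C@H](c3c(OCc5ccccc5)cc(OCc5ccccc5)c(C=O)c3[O-])[C@H]2OCc5ccccc5)cc1.[Na+] | intermediate
12 | o-hydroxybenzhydrol: ring A of the middle unit (top unit at C8, free O1–H, 5,7-di-O-benzyl) joined through the carbinol carbon (either epimer) to C8 of the tetra-O-benzyl bottom unit | C(c5ccccc5)Oc1ccc([C@H]2Oc3cc(OCc5ccccc5)cc(OCc5ccccc5)c3[C@H](c3c(OCc5ccccc5)cc(OCc5ccccc5)c(C(O)c6c(OCc5ccccc5)cc(OCc5ccccc5)c7c6O[C@H](c8ccc(OCc5ccccc5)cc8)[C@H](OCc5ccccc5)C7)c3O)[C@H]2OCc5ccccc5)cc1 | intermediate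
13 | 1-(benzyloxy)-4-ethynylbenzene | C#Cc1ccc(OCc2ccccc2)cc1 | starting material
14 | pinacolborane | CC1(C)OBOC1(C)C | starting material
15 | (Z)-2-[2-(4-benzyloxyphenyl)ethenyl]-4,4,5,5-tetramethyl-1,3,2-dioxaborolane | C(c5ccccc5)Oc1ccc(/C=C\B2OC(C)(C)C(C)(C)O2)cc1 | intermediate
16 | o-quinone methide: 3,5-bis(benzyloxy)-6-[(Z)-(bottom unit-8-yl)methylidene]-2-(top unit-4β-yl)cyclohexa-2,4-dien-1-one, bottom-unit aryl on the carbonyl side | C(c5ccccc5)Oc1ccc([C@H]2Oc3cc(OCc5ccccc5)cc(OCc5ccccc5)c3[C@H](C3=C(OCc5ccccc5)C=C(OCc5ccccc5)/C(=C/c6c(OCc5ccccc5)cc(OCc5ccccc5)c7c6O[C@H](c8ccc(OCc5ccccc5)cc8)[C@H](OCc5ccccc5)C7)C3=O)[C@H]2OCc5ccccc5)cc1 | intermediate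
17 | perbenzylated trimer with pinacol boronate at C3 of the middle unit (middle ring C 2,3-cis-3,4-trans, mirror-image series) | C(c5ccccc5)Oc1ccc([C@H]2Oc3cc(OCc5ccccc5)cc(OCc5ccccc5)c3[C@H](c3c(OCc5ccccc5)cc(OCc5ccccc5)c4c3O[C@@H](c9ccc(OCc5ccccc5)cc9)[C@@H](B9OC(C)(C)C(C)(C)O9)[C@@H]4c6c(OCc5ccccc5)cc(OCc5ccccc5)c7c6O[C@H](c8ccc(OCc5ccccc5)cc8)[C@H](OCc5ccccc5)C7)[C@H]2OCc5ccccc5)cc1 | intermediate
18 | perbenzylated trimer with free 3-hydroxyl on the middle unit | C(c5ccccc5)Oc1ccc([C@H]2Oc3cc(OCc5ccccc5)cc(OCc5ccccc5)c3[C@H](c3c(OCc5ccccc5)cc(OCc5ccccc5)c4c3O[C@@H](c9ccc(OCc5ccccc5)cc9)[C@@H](O)[C@@H]4c6c(OCc5ccccc5)cc(OCc5ccccc5)c7c6O[C@H](c8ccc(OCc5ccccc5)cc8)[C@H](OCc5ccccc5)C7)[C@H]2OCc5ccccc5)cc1 | intermediate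
19 | CNP0191553.2: top (2R,3R,4R), middle (2S,3S,4R), bottom (2R,3R) | Oc1ccc([C@H]2Oc3cc(O)cc(O)c3[C@H](c3c(O)cc(O)c4c3O[C@@H](c3ccc(O)cc3)[C@@H](O)[C@@H]4c3c(O)cc(O)c4c3O[C@H](c3ccc(O)cc3)[C@H](O)C4)[C@H]2O)cc1 | target

## Step count and least certain steps

Total: 11 steps. Longest linear sequence: 9 steps (steps 1, 2, 3, 4, 5, 7, 9, 10, 11); steps 6 and 8 lie on side branches.

Step 9 (key step, new method). Several processes may defeat it:
- Low reactivity: the methide is stabilised by six oxygen substituents on its two aryl rings and the alkenylboronate is only a moderate π-nucleophile, so 16 may revert, dimerise or decompose before it is trapped.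
- Poor facial selectivity, if the chiral acid and the two resident flavan units are mismatched.
- Exo approach, or a fully stepwise course with rotation about C2–C3 before closure, which would invert the 3,4- or the 2,3-relationship.
- Transfer of the alkenyl group from boron to C4 with loss of boron.
- Acid-induced ionisation of the top C4–C8 bond.

The fallback uses known chemistry only, gives up the cycloaddition and brings in the middle unit as a preformed mirror-image monomer. It sets out from 1, uses 3 and 4, and returns at 18. Heating 1 in weakly basic aqueous buffer under argon equilibrates C2 through the ring-opened quinone methide of ring B and gives, after separation and recycling of 1, (2S,3R)-afzelechin F1. Benzylation as in step 1 gives its 5,7,4′-tri-O-benzyl ether F2. Dess–Martin oxidation gives the flavan-3-one F3, and LiBH(s-Bu)3 at −78 °C delivers hydride anti to the 2-aryl group to give 5,7,4′-tri-O-benzyl-ent-epiafzelechin F4. DDQ with 2-ethoxyethanol, as in step 3, gives the 4-(2-ethoxyethoxy) ether F5. TMSOTf-promoted coupling of F5 with an excess of 3 forms the 3,4-trans bond to C8 of the bottom unit and gives the dimer F6. A second TMSOTf coupling of F6 with 4 joins C4 of the top unit to C8 of the middle unit and gives 18, from which step 11 follows.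

Step 4. The cation may attack the carbon of 5 that lies between the two benzyloxy groups, or the oxygen, and the product may be alkylated a second time; all of these lower the amount of 6. The fallback removes the regiochemical choice by using a symmetric nucleophile; it sets out from 4 and returns at 8, so it also replaces step 5. Lewis-acid-promoted alkylation of an excess of phloroglucinol by 4 gives the triol 2-(3,5,7,4′-tetra-O-benzyl-epiafzelechin-4β-yl)benzene-1,3,5-triol F7. Vilsmeier–Haack formylation (POCl3, DMF, then water) gives 2,4,6-trihydroxy-3-(3,5,7,4′-tetra-O-benzyl-epiafzelechin-4β-yl)benzaldehyde F8, there being only one kind of ring CH. Benzyl bromide (2 equiv) with K2CO3 etherifies the hydroxyl para to the formyl group and the unhindered ortho hydroxyl, while the hydrogen-bonded hydroxyl wedged between the formyl group and the flavanyl group stays free, which gives 8.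

Step 7. Addition of a 2,6-dioxygenated aryllithium to a doubly ortho-substituted, aryloxide-deactivated aldehyde may be slow, so that proton transfer or decomposition of 10 on warming competes; 12 may also ionise during work-up or on acidic silica. The fallback reverses the polarity; it sets out from 9 and 6 and returns at 12. Aryllithium 10, made from 9 as before, is quenched with DMF to give 8-formyl-3,5,7,4′-tetra-O-benzyl-epiafzelechin F9. The bromomagnesium aryloxide of 6 (EtMgBr, toluene) then adds through its only free ortho carbon to F9 in an ortho-specific hydroxyalkylation and gives 12.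

Step 8. Incomplete Z-selectivity, or later Z-to-E isomerisation, would carry the E-alkene into step 9 and end in the 2,3-trans series. The fallback sets out from 13 and returns at 15. Deprotonation with n-BuLi, borylation with 2-isopropoxy-4,4,5,5-tetramethyl-1,3,2-dioxaborolane and quenching with ethereal HCl give the alkynylboronate 2-[(4-benzyloxyphenyl)ethynyl]-4,4,5,5-tetramethyl-1,3,2-dioxaborolane F10. Syn-hydrozirconation with Cp2Zr(H)Cl places zirconium on the boron-bearing carbon, and protonolysis with water then gives 15 with aryl and boron cis.

## Further compounds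

F1 | step 9 | (2S,3R)-afzelechin (ent-afzelechin) | Oc1cc(O)c2c(c1)O[C@@H](c1ccc(O)cc1)[C@H](O)C2
F2 | step 9 | 5,7,4′-tri-O-benzyl-(2S,3R)-afzelechin | C(c5ccccc5)Oc1cc(OCc5ccccc5)c2c(c1)O[C@@H](c1ccc(OCc5ccccc5)cc1)[C@H](O)C2
F3 | step 9 | (2S)-5,7-bis(benzyloxy)-2-[4-(benzyloxy)phenyl]chroman-3-one | C(c5ccccc5)Oc1cc(OCc5ccccc5)c2c(c1)O[C@@H](c1ccc(OCc5ccccc5)cc1)C(=O)C2
F4 | step 9 | 5,7,4′-tri-O-benzyl-ent-epiafzelechin, (2S,3S) | C(c5ccccc5)Oc1cc(OCc5ccccc5)c2c(c1)O[C@@H](c1ccc(OCc5ccccc5)cc1)[C@@H](O)C2
F5 | step 9 | 5,7,4′-tri-O-benzyl-4-(2-ethoxyethoxy)-ent-epiafzelechin (3,4-trans) | C(c5ccccc5)Oc1cc(OCc5ccccc5)c2c(c1)O[C@@H](c1ccc(OCc5ccccc5)cc1)[C@@H](O)[C@@H]2OCCOCC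
F6 | step 9 | dimer: 5,7,4′-tri-O-benzyl-ent-epiafzelechin-(4α→8)-3,5,7,4′-tetra-O-benzyl-epiafzelechin | C(c5ccccc5)Oc1cc(OCc5ccccc5)c2c(c1)O[C@@H](c1ccc(OCc5ccccc5)cc1)[C@@H](O)[C@@H]2c1c(OCc5ccccc5)cc(OCc5ccccc5)c2c1O[C@H](c1ccc(OCc5ccccc5)cc1)[C@H](OCc5ccccc5)C2
F7 | step 4 | 2-(3,5,7,4′-tetra-O-benzyl-epiafzelechin-4β-yl)benzene-1,3,5-triol | C(c5ccccc5)Oc1ccc([C@H]2Oc3cc(OCc5ccccc5)cc(OCc5ccccc5)c3[C@H](c3c(O)cc(O)cc3O)[C@H]2OCc5ccccc5)cc1
F8 | step 4 | 2,4,6-trihydroxy-3-(3,5,7,4′-tetra-O-benzyl-epiafzelechin-4β-yl)benzaldehyde | C(c5ccccc5)Oc1ccc([C@H]2Oc3cc(OCc5ccccc5)cc(OCc5ccccc5)c3[C@H](c3c(O)cc(O)c(C=O)c3O)[C@H]2OCc5ccccc5)cc1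
F9 | step 7 | 8-formyl-3,5,7,4′-tetra-O-benzyl-epiafzelechin | O=Cc1c(OCc5ccccc5)cc(OCc5ccccc5)c2c1O[C@H](c3ccc(OCc5ccccc5)cc3)[C@H](OCc5ccccc5)C2
F10 | step 8 | 2-[(4-benzyloxyphenyl)ethynyl]-4,4,5,5-tetramethyl-1,3,2-dioxaborolane | C(c5ccccc5)Oc1ccc(C#CB2OC(C)(C)C(C)(C)O2)cc1
A1 | alternative 1 | cyclopropyl pivalate: 2-(4-benzyloxyphenyl) trans to pivaloyloxy, 3-[4,6-bis(benzyloxy)-2-hydroxy-3-(top unit-4β-yl)phenyl] cis to pivaloyloxy | C(c5ccccc5)Oc1ccc([C@H]2Oc3cc(OCc5ccccc5)cc(OCc5ccccc5)c3[C@H](c3c(OCc5ccccc5)cc(OCc5ccccc5)c([C@@H]4[C@H](OC(=O)C(C)(C)C)[C@H]4c9ccc(OCc5ccccc5)cc9)c3O)[C@H]2OCc5ccccc5)cc1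
A2 | alternative 1 | perbenzylated trimer with pivaloate on O3 of the middle unit | C(c5ccccc5)Oc1ccc([C@H]2Oc3cc(OCc5ccccc5)cc(OCc5ccccc5)c3[C@H](c3c(OCc5ccccc5)cc(OCc5ccccc5)c4c3O[C@@H](c9ccc(OCc5ccccc5)cc9)[C@@H](OC(=O)C(C)(C)C)[C@@H]4c6c(OCc5ccccc5)cc(OCc5ccccc5)c7c6O[C@H](c8ccc(OCc5ccccc5)cc8)[C@H](OCc5ccccc5)C7)[C@H]2OCc5ccccc5)cc1
A3 | alternative 2 | (E)-3-(3,5,7,4′-tetra-O-benzyl-epiafzelechin-8-yl)prop-2-enal | O=C/C=C/c6c(OCc5ccccc5)cc(OCc5ccccc5)c7c6O[C@H](c8ccc(OCc5ccccc5)cc8)[C@H](OCc5ccccc5)C7
A4 | alternative 2 | 5-(benzyloxy)-2-(3,5,7,4′-tetra-O-benzyl-epiafzelechin-4β-yl)benzene-1,3-diol | C(c5ccccc5)Oc1ccc([C@H]2Oc3cc(OCc5ccccc5)cc(OCc5ccccc5)c3[C@H](c3c(O)cc(OCc5ccccc5)cc3O)[C@H]2OCc5ccccc5)cc1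
A5 | alternative 2 | trimer whose middle unit is a 4-aryl-chroman-2-ol (both anomers) with free 7-hydroxyl | C(c5ccccc5)Oc1ccc([C@H]2Oc3cc(OCc5ccccc5)cc(OCc5ccccc5)c3[C@H](c3c(O)cc(OCc5ccccc5)c4c3OC(O)C[C@@H]4c6c(OCc5ccccc5)cc(OCc5ccccc5)c7c6O[C@H](c8ccc(OCc5ccccc5)cc8)[C@H](OCc5ccccc5)C7)[C@H]2OCc5ccccc5)cc1
A6 | alternative 3 | 2-(benzyloxy)-3-[4-(benzyloxy)phenyl]-3-[3,5-bis(benzyloxy)-2-(top unit-4β-yl)phenoxy]propanal, configured as C3 and C2 of the middle unit | C(c5ccccc5)Oc1ccc([C@H]2Oc3cc(OCc5ccccc5)cc(OCc5ccccc5)c3[C@H](c3c(OCc5ccccc5)cc(OCc5ccccc5)cc3O[C@@H](c9ccc(OCc5ccccc5)cc9)[C@@H](OCc5ccccc5)C=O)[C@H]2OCc5ccccc5)cc1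
A7 | alternative 3 | perbenzylated trimer (twelve benzyl ethers) | C(c5ccccc5)Oc1ccc([C@H]2Oc3cc(OCc5ccccc5)cc(OCc5ccccc5)c3[C@H](c3c(OCc5ccccc5)cc(OCc5ccccc5)c4c3O[C@@H](c9ccc(OCc5ccccc5)cc9)[C@@H](OCc5ccccc5)[C@@H]4c6c(OCc5ccccc5)cc(OCc5ccccc5)c7c6O[C@H](c8ccc(OCc5ccccc5)cc8)[C@H](OCc5ccccc5)C7)[C@H]2OCc5ccccc5)cc1
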